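Early times bear out one part of your hunch: at 4.00 min the epsilon run held 8.8% of target and the zeta run 13.5%, about in step with their catalyst charges. I doubted the other part, that the flattening was equilibrium.

| flask | substrate | capture agent | free catalyst | remark |
|---|---|---|---|---|
| epsilon | 2 M | 2 M | 5 mM | run made earlier |
| zeta | 2 M | 2 M | 7.5 mM | run made earlier |
| flask | 2.0 M | 2.00 M | 10 mM |  |

| run | time / min | target / % | substrate / % |
|---|---|---|---|
| epsilon | 4.00 | 8.8 | 90.9 |
| epsilon | 8.00 | 11.1 | 88.5 |
| epsilon | 10.0 | 12.3 | 87.3 |
| epsilon | 15.0 | 11.7 | 87.1 |
| epsilon | 20.0 | 12.7 | 86.8 |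
| epsilon | 25.0 | 12.7 | 87.3 |
| zeta | 4.00 | 13.5 | 86.4 |
| zeta | 8.00 | 16.9 | 82.1 |
| zeta | 10.0 | 17.7 | 82.1 |
| zeta | 15.0 | 18.6 | 80.6 |
| zeta | 20.0 | 18.7 | 80.6 |
| zeta | 25.0 | 18.5 | 81.1 |

(standard deviation of a reading: 0.5 percentage points)

- factor on the rate of making target when 5.0% of the substrate are converted if free catalyst is charged twice over
- factor on the rate when 5.0% of the substrate are converted if free catalyst is charged at 100 mM instead

- the earlier runs were read with a standard deviation of 0.5 percentage points

At 25.0 min the epsilon run stood at 12.7% and the zeta run at 18.5%, with substrate left in each, so the level moved with the charge. I read that as catalyst being lost.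

So I counted target made per catalyst charged, the turnover budget (the usual turnover number): 50.8 in the epsilon run and 49.3 in the zeta run. Given the scatter, I took these as one number, their mean 50.1.

At the asked conversion I reckoned the flask to have made 100 mM of target, at a cost of 2.00 mM of catalyst at each of these charges. I took the rate to follow what still worked, at the same substrate and capture agent. This gave me factors of 2.25 and 12.2.

The forecast, on the same count, said 2.25 and 12.25, in its words “the catalyst is dying, not the reaction equilibrating”.

The flask gave 2.24 and 12.2.

    substrate + free catalyst ⇌ catalyst intermediate (K = 0.493 M⁻¹, k = 9.00 M⁻¹ min⁻¹)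
    catalyst intermediate → free catalyst + target (k = 731 min⁻¹)
    catalyst intermediate + capture agent → trapped intermediate (k = 7.22 M⁻¹ min⁻¹)

At the charged capture agent the catalyst intermediate released target 50.6 times per capture, the budget seen from the constants, and on this flask's charge 50.1 turnovers came to 25.0% of target, against 25.3% held at 25.0 min with 99.8% of its catalyst trapped. The simulated run of this flask without capture is the proof: there the rate at the asked conversion was 1.26 times the actual one, and the budget's count gives 1.25. With capture gone, the apparent order in free catalyst at that conversion went from 1.2 to 1.0.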